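**Retrosynthetic overview**

1. Target ⇐ the C19 acetate comes from an axial C19 nitrile; the C8 methylidene and the C9 side chain come from a C9 ketone (α-methylenation, 1,2-addition, palladium/formate hydrogenolysis).
2. The 7α-hydroxyl is the isopropenyl-bearing stereocentre of (R)-carvone, converted by Criegee rearrangement with retention.
3. Key disconnection: ring A is taken off ring B by cutting C3–C4 and C1–C10 (and C4–C5), giving (R)-carvone (ring B with C20), propanenitrile (C4, C18, C19) and (R)-4-(chloromethyl)-1,3,2-dioxathiolane 2,2-dioxide (C1–C2–C3 with the C2 oxygen).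
4. Enabling feature: the methyl-bearing quaternary C10 and the ring-fusion C5 are the α- and β-carbons of a ring-B enone once C9 is a carbonyl, and C4 carries a carbon (C19) that can be a nitrile. C5 is then an acceptor, C10 an enolate carbon and C4 a nitrile-anion carbon, so the 1,3-related C10/C4 pair can be bridged by the bis-electrophile C1–C2(O)–C3.
5. Ring order: ring B is bought (carvone); ring A is closed in the key step.

Key step: step 2

Remark: labdane numbering is used throughout (C1–C10 decalin with C5/C10 ring fusion, C18 = 4α-methyl, C19 = 4β axial carbon, C20 = 10β-methyl, C17 = exocyclic carbon on C8, C11–C13 and C16 = side chain on C9); (R)-carvone, propanenitrile, (R)-3-chloropropane-1,2-diol and 2-(2-bromoethyl)-2-methyl-1,3-dioxolane are taken as commercial.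

**Route**

Step 1
Reactants: 1 (R)-3-chloropropane-1,2-diol
Product: 3 (R)-4-(chloromethyl)-1,3,2-dioxathiolane 2,2-dioxide, via cyclic sulfite 2 (not isolated)
Conditions: SOCl2, CH2Cl2, 40 °C; then RuCl3 (cat.), NaIO4, MeCN/H2O, 0 °C
Reagents that add atoms: thionyl chloride O=S(Cl)Cl; sodium periodate [Na+].[O-]I(=O)(=O)=O
Why: Cyclic sulfite formation from a 1,2-diol followed by RuCl3-catalysed periodate oxidation at sulfur is the standard route to 1,2-cyclic sulfates, and no bond to the stereocentre is touched, so the (R) configuration is kept.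

Step 2
Reactants: 4 (R)-carvone, 5 propanenitrile, 3 (R)-4-(chloromethyl)-1,3,2-dioxathiolane 2,2-dioxide
Product: 10 2α-hydroxy-4α,10β-dimethyl-9-oxo-7α-(prop-1-en-2-yl)-5α-decalin-4β-carbonitrile (trans-fused), via 2-lithiopropanenitrile 6 (not isolated), via lithium enolate 7 (not isolated), via chloro sulfate lithium salt 8 (not isolated), via decalin sulfate lithium salt 9 (not isolated)
Conditions: LiN(i-Pr)2, THF, −78 °C; 4, DMPU, −78 → −30 °C; 3, −30 → 0 °C; LiN(i-Pr)2, −78 → 0 °C; then H2SO4 (cat.), H2O, THF, 25 °C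
Reagents that add atoms: none
Why: Mechanism: 2-lithiopropanenitrile adds 1,4 to carvone at C5, the resulting C10 lithium enolate is C-alkylated by the ring CH2 of the cyclic sulfate (C1–C10), the second charge of LiN(i-Pr)2 deprotonates the nitrile and the C4 carbanion displaces chloride at C3 (C3–C4), and acid hydrolysis of the sulfate monoester frees the C2 hydroxyl. The closest known reaction types are the conjugate addition–enolate alkylation three-component coupling of enones, C-alkylation of enolates by 1,2-cyclic sulfates and intramolecular nitrile anion alkylation. Ring A closes 6-exo-tet at C3. C5 is set by axial attack anti to the C7 isopropenyl group, C10 by alkylation anti to the new C5 substituent (held pseudoaxial by strain against the C10 methyl), which puts C1 and C4 trans and hence gives the trans-decalin, and C4 by the chair transition state in which the small, linear metalated nitrile sits anti to H-5 and syn-axial to the C10 methyl while the C18 methyl eclipses H-5, so the nitrile (C19) ends axial and β; C2 is not formed but carried over with retention from the (R)-sulfate (its C–O bond is never broken) and sits equatorial in that chair. The step needs the order enolate first, nitrile anion second, which is secured by adding the second base only after the enolate has been consumed, and the site order sulfate carbon before alkyl chloride, which is intrinsic to the reagent. Closure of a C8 enolate onto C3 (giving a bicyclo[3.3.1]nonanone) is the competing pathway and is disfavoured because at −78 °C the nitrile anion is by far the better nucleophile.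

Step 3
Reactants: 10 2α-hydroxy-4α,10β-dimethyl-9-oxo-7α-(prop-1-en-2-yl)-5α-decalin-4β-carbonitrile
Product: 12 4β-cyano-4α,10β-dimethyl-9-oxo-5α-decalin-2α,7α-diyl diacetate, via methoxy hydroperoxide 11 (not isolated)
Conditions: O3, CH2Cl2/MeOH, −78 °C; then Ac2O, Et3N, DMAP, 0 → 25 °C
Reagents that add atoms: ozone [O-][O+]=O; methanol CO; acetic anhydride CC(=O)OC(C)=O
Why: Ozonolysis in methanol gives the α-methoxy hydroperoxide, whose peracetate undergoes Criegee rearrangement with migration of C7 to oxygen with retention, so the carvone stereocentre becomes the 7α-oxygen (the free C2 hydroxyl is acetylated at the same time).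

Step 4
Reactants: 12 4β-cyano-4α,10β-dimethyl-9-oxo-5α-decalin-2α,7α-diyl diacetate
Product: 13 2α,7α-dihydroxy-4α,10β-dimethyl-9-oxo-5α-decalin-4β-carbonitrile
Conditions: HCl (cat.), MeOH, 0 → 25 °C
Reagents that add atoms: none
Why: Acid-catalysed transesterification removes both acetates without forming the C8 enolate that would expel the C7 oxygen, so both carbinol configurations stay untouched.

Step 5
Reactants: 13 2α,7α-dihydroxy-4α,10β-dimethyl-9-oxo-5α-decalin-4β-carbonitrile
Product: 14 2α,7α-bis(tert-butyldimethylsilyloxy)-4α,10β-dimethyl-9-oxo-5α-decalin-4β-carbonitrile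
Conditions: TBSOTf, 2,6-lutidine, CH2Cl2, −78 → 0 °C
Reagents that add atoms: tert-butyldimethylsilyl trifluoromethanesulfonate CC(C)(C)[Si](C)(C)OS(=O)(=O)C(F)(F)F
Why: Silyl triflate silylation masks both secondary hydroxyls against the bases, organometallic and hydride reagents of steps 6 to 10 and touches no stereocentre.

Step 6
Reactants: 14 2α,7α-bis(tert-butyldimethylsilyloxy)-4α,10β-dimethyl-9-oxo-5α-decalin-4β-carbonitrile
Product: 17 2α,7α-bis(tert-butyldimethylsilyloxy)-4α,10β-dimethyl-8-methylidene-9-oxo-5α-decalin-4β-carbonitrile, via Mannich base 15 (not isolated), via ammonium iodide 16 (not isolated)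
Conditions: LiN(i-Pr)2, THF, −78 °C; Me2N=CH2+ I−, −78 → 0 °C; MeI, CH2Cl2, 25 °C; then aq. NaHCO3
Reagents that add atoms: dimethyl(methylidene)ammonium iodide C=[N+](C)C.[I-]
Why: C8 is the only enolisable position of the C9 ketone (C10 is quaternary), so enolate Mannich reaction, N-methylation and elimination of trimethylamine install the C17 methylidene regiospecifically, and at −78 °C the enolate should not expel the β-silyloxy group.

Step 7
Reactants: 17 2α,7α-bis(tert-butyldimethylsilyloxy)-4α,10β-dimethyl-8-methylidene-9-oxo-5α-decalin-4β-carbonitrile, 18 2-(2-bromoethyl)-2-methyl-1,3-dioxolane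
Product: 21 2α,7α-bis(tert-butyldimethylsilyloxy)-4β-cyano-4α,10β-dimethyl-8-methylidene-9-[2-(2-methyl-1,3-dioxolan-2-yl)ethyl]-5α-decalin-9-yl methyl carbonate (C9 configuration not fixed), via Grignard reagent 19 (not isolated), via magnesium alkoxide 20 (not isolated)
Conditions: 18, Mg, THF, 25 °C; CeCl3, −78 °C; 17; then ClCO2Me, −78 → 25 °C
Reagents that add atoms: methyl chloroformate COC(=O)Cl
Why: 1,2-Addition of the CeCl3-modified Grignard reagent to the non-enolisable enone carbonyl (cerium suppresses conjugate addition) and in situ acylation of the tertiary alkoxide give the allylic carbonate, whose C9 configuration does not matter because it is erased in step 8.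

Step 8
Reactants: 21 allylic methyl carbonate
Product: 22 2α,7α-bis(tert-butyldimethylsilyloxy)-13,13-(ethylenedioxy)-14,15-dinorlabd-8(17)-ene-19-nitrile
Conditions: Pd(OAc)2 (cat.), n-Bu3P (cat.), HCO2H, Et3N, THF, 40 °C
Reagents that add atoms: none
Why: Palladium-catalysed formate hydrogenolysis of an allylic carbonate: the allylpalladium formate spanning C9–C8–C17 loses CO2 and the palladium hydride delivers hydrogen to the more substituted terminus C9, keeping the C8=C17 methylidene; the two faces of the allyl complex interconvert through the C17 σ-bound form and hydrogen should be delivered from the α-face, opposite the C10 methyl, so that the side chain ends equatorial (9β) and away from the axial 7α-silyloxy group.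

Step 9
Reactants: 22 2α,7α-bis(tert-butyldimethylsilyloxy)-13,13-(ethylenedioxy)-14,15-dinorlabd-8(17)-ene-19-nitrile
Product: 23 2α,7α-bis(tert-butyldimethylsilyloxy)-13,13-(ethylenedioxy)-14,15-dinorlabd-8(17)-en-19-al
Conditions: i-Bu2AlH, toluene, −78 → 0 °C; then aq. tartaric acid
Reagents that add atoms: water O
Why: i-Bu2AlH adds once to the hindered axial nitrile and the aluminium imide is hydrolysed to the aldehyde on work-up, while silyl ethers, dioxolane and alkene are inert and the quaternary C4 cannot epimerise.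

Step 10
Reactants: 23 2α,7α-bis(tert-butyldimethylsilyloxy)-13,13-(ethylenedioxy)-14,15-dinorlabd-8(17)-en-19-al
Product: 24 2α,7α-bis(tert-butyldimethylsilyloxy)-13,13-(ethylenedioxy)-14,15-dinorlabd-8(17)-en-19-ol
Conditions: NaBH4, MeOH, 0 °C
Reagents that add atoms: none
Why: Borohydride reduction of the neopentyl aldehyde gives the C19 primary alcohol and involves no stereocentre.

Step 11
Reactants: 24 2α,7α-bis(tert-butyldimethylsilyloxy)-13,13-(ethylenedioxy)-14,15-dinorlabd-8(17)-en-19-ol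
Product: 25 2α,7α-bis(tert-butyldimethylsilyloxy)-13,13-(ethylenedioxy)-14,15-dinorlabd-8(17)-en-19-yl acetate
Conditions: Ac2O, pyridine, DMAP (cat.), CH2Cl2, 25 °C
Reagents that add atoms: acetic anhydride CC(=O)OC(C)=O
Why: DMAP-catalysed acetylation of the only free hydroxyl.

Step 12
Reactants: 25 2α,7α-bis(tert-butyldimethylsilyloxy)-13,13-(ethylenedioxy)-14,15-dinorlabd-8(17)-en-19-yl acetate
Product: 26 19-acetoxy-2α,7α-dihydroxy-14,15-dinorlabd-8(17)-en-13-one
Conditions: aq. HF, MeCN, 0 → 25 °C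
Reagents that add atoms: water O
Why: Aqueous HF cleaves both silyl ethers and hydrolyses the dioxolane, while the primary acetate, the exocyclic alkene and the allylic C7 carbinol should survive at low temperature.

**Compound list**

1 | (R)-3-chloropropane-1,2-diol | ClC[C@H](O)CO | starting material
2 | (4R)-4-(chloromethyl)-1,3,2-dioxathiolane 2-oxide (cyclic sulfite, both configurations at sulfur) | ClC[C@H]1COS(=O)O1 | intermediate
3 | (R)-4-(chloromethyl)-1,3,2-dioxathiolane 2,2-dioxide (cyclic sulfate) | ClC[C@H]1COS(=O)(=O)O1 | intermediate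
4 | (R)-carvone, (5R)-2-methyl-5-(prop-1-en-2-yl)cyclohex-2-en-1-one | CC1=CC[C@H](CC1=O)C(C)=C | starting material
5 | propanenitrile | CCC#N | starting material
6 | 2-lithiopropanenitrile | C[CH-]C#N.[Li+] | intermediate
7 | lithium 3-(1-cyanoethyl)-2-methyl-5-(prop-1-en-2-yl)cyclohex-1-en-1-olate (3,5-trans, carvone centre unchanged, nitrile-bearing carbon as both epimers) | C1[C@H](C(C)=C)C[C@H](C(C)=C1[O-])C(C)C#N.[Li+] | intermediate
8 | lithium (2R)-1-chloro-3-[2-(1-cyanoethyl)-1-methyl-6-oxo-4-(prop-1-en-2-yl)cyclohexyl]propan-2-yl sulfate (new chain trans to the cyanoethyl group, isopropenyl trans to the cyanoethyl group) | C1[C@H](C(C)=C)C[C@H]([C@](C)(C[C@@H](OS(=O)(=O)[O-])CCl)C1=O)C(C)C#N.[Li+] | intermediate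
9 | lithium 4β-cyano-4α,10β-dimethyl-9-oxo-7α-(prop-1-en-2-yl)-5α-decalin-2α-yl sulfate | C1[C@H](C(C)=C)C[C@H]2[C@@](C)(C#N)C[C@H](OS(=O)(=O)[O-])C[C@]2(C)C1=O.[Li+] | intermediate
10 | 2α-hydroxy-4α,10β-dimethyl-9-oxo-7α-(prop-1-en-2-yl)-5α-decalin-4β-carbonitrile | C1[C@H](C(C)=C)C[C@H]2[C@@](C)(C#N)C[C@H](O)C[C@]2(C)C1=O | intermediate
11 | 7α-(1-hydroperoxy-1-methoxyethyl)-2α-hydroxy-4α,10β-dimethyl-9-oxo-5α-decalin-4β-carbonitrile | C1[C@H](C(C)(OC)OO)C[C@H]2[C@@](C)(C#N)C[C@H](O)C[C@]2(C)C1=O | intermediate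
12 | 4β-cyano-4α,10β-dimethyl-9-oxo-5α-decalin-2α,7α-diyl diacetate | C1[C@H](OC(C)=O)C[C@H]2[C@@](C)(C#N)C[C@H](OC(C)=O)C[C@]2(C)C1=O | intermediate
13 | 2α,7α-dihydroxy-4α,10β-dimethyl-9-oxo-5α-decalin-4β-carbonitrile | C1[C@H](O)C[C@H]2[C@@](C)(C#N)C[C@H](O)C[C@]2(C)C1=O | intermediate
14 | 2α,7α-bis(tert-butyldimethylsilyloxy)-4α,10β-dimethyl-9-oxo-5α-decalin-4β-carbonitrile | C1[C@H](O[Si](C)(C)C(C)(C)C)C[C@H]2[C@@](C)(C#N)C[C@H](O[Si](C)(C)C(C)(C)C)C[C@]2(C)C1=O | intermediate
15 | 8-[(dimethylamino)methyl] derivative of 14 (C8 epimers) | CN(C)CC1[C@H](O[Si](C)(C)C(C)(C)C)C[C@H]2[C@@](C)(C#N)C[C@H](O[Si](C)(C)C(C)(C)C)C[C@]2(C)C1=O | intermediate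
16 | 8-[(trimethylammonio)methyl] derivative of 14, iodide | C[N+](C)(C)CC1[C@H](O[Si](C)(C)C(C)(C)C)C[C@H]2[C@@](C)(C#N)C[C@H](O[Si](C)(C)C(C)(C)C)C[C@]2(C)C1=O.[I-] | intermediate
17 | 2α,7α-bis(tert-butyldimethylsilyloxy)-4α,10β-dimethyl-8-methylidene-9-oxo-5α-decalin-4β-carbonitrile | C=C1[C@H](O[Si](C)(C)C(C)(C)C)C[C@H]2[C@@](C)(C#N)C[C@H](O[Si](C)(C)C(C)(C)C)C[C@]2(C)C1=O | intermediate
18 | 2-(2-bromoethyl)-2-methyl-1,3-dioxolane | CC1(CCBr)OCCO1 | starting material
19 | [2-(2-methyl-1,3-dioxolan-2-yl)ethyl]magnesium bromide | CC1(CC[Mg]Br)OCCO1 | intermediate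
20 | bromomagnesium 2α,7α-bis(tert-butyldimethylsilyloxy)-4β-cyano-4α,10β-dimethyl-8-methylidene-9-[2-(2-methyl-1,3-dioxolan-2-yl)ethyl]-5α-decalin-9-olate (C9 not fixed) | C=C1[C@H](O[Si](C)(C)C(C)(C)C)C[C@H]2[C@@](C)(C#N)C[C@H](O[Si](C)(C)C(C)(C)C)C[C@]2(C)C1(O[Mg]Br)CCC3(C)OCCO3 | intermediate
21 | 2α,7α-bis(tert-butyldimethylsilyloxy)-4β-cyano-4α,10β-dimethyl-8-methylidene-9-[2-(2-methyl-1,3-dioxolan-2-yl)ethyl]-5α-decalin-9-yl methyl carbonate (C9 not fixed) | C=C1[C@H](O[Si](C)(C)C(C)(C)C)C[C@H]2[C@@](C)(C#N)C[C@H](O[Si](C)(C)C(C)(C)C)C[C@]2(C)C1(OC(=O)OC)CCC3(C)OCCO3 | intermediate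
22 | 2α,7α-bis(tert-butyldimethylsilyloxy)-13,13-(ethylenedioxy)-14,15-dinorlabd-8(17)-ene-19-nitrile (5α-H, 9α-H) | C=C1[C@H](O[Si](C)(C)C(C)(C)C)C[C@H]2[C@@](C)(C#N)C[C@H](O[Si](C)(C)C(C)(C)C)C[C@]2(C)[C@H]1CCC3(C)OCCO3 | intermediate
23 | 2α,7α-bis(tert-butyldimethylsilyloxy)-13,13-(ethylenedioxy)-14,15-dinorlabd-8(17)-en-19-al | C=C1[C@H](O[Si](C)(C)C(C)(C)C)C[C@H]2[C@@](C)(C=O)C[C@H](O[Si](C)(C)C(C)(C)C)C[C@]2(C)[C@H]1CCC3(C)OCCO3 | intermediate
24 | 2α,7α-bis(tert-butyldimethylsilyloxy)-13,13-(ethylenedioxy)-14,15-dinorlabd-8(17)-en-19-ol | C=C1[C@H](O[Si](C)(C)C(C)(C)C)C[C@H]2[C@@](C)(CO)C[C@H](O[Si](C)(C)C(C)(C)C)C[C@]2(C)[C@H]1CCC3(C)OCCO3 | intermediate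
25 | 2α,7α-bis(tert-butyldimethylsilyloxy)-13,13-(ethylenedioxy)-14,15-dinorlabd-8(17)-en-19-yl acetate | C=C1[C@H](O[Si](C)(C)C(C)(C)C)C[C@H]2[C@@](C)(COC(C)=O)C[C@H](O[Si](C)(C)C(C)(C)C)C[C@]2(C)[C@H]1CCC3(C)OCCO3 | intermediate
26 | 19-acetoxy-2α,7α-dihydroxy-14,15-dinorlabd-8(17)-en-13-one | C=C1[C@H](O)C[C@H]2[C@@](C)(COC(C)=O)C[C@H](O)C[C@]2(C)[C@H]1CCC(C)=O | target

**Count and risks**

Total step count: 12. Longest linear sequence: 12 steps (1 → 3 → 10 → 26); 11 steps from (R)-carvone.

Steps most likely to fail: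

Step 2. The lithiated nitrile may add 1,2 instead of 1,4; the tetrasubstituted enolate may be C-alkylated only sluggishly by the cyclic sulfate (proton transfer or attack at oxygen instead); or a C8 enolate may close onto C3 in place of the nitrile anion. The fallback sets out from 4 and comes back at 14. It installs the C7 oxygen before the annulation, uses a doubly allylic bis-electrophile and makes the C2 oxygen by oxidative cleavage and equilibrating reduction. Criegee rearrangement of 4 itself (O3, MeOH; Ac2O, Et3N, DMAP) would give (1R)-4-methyl-5-oxocyclohex-3-en-1-yl acetate F1. Acid-catalysed methanolysis would give (R)-5-hydroxy-2-methylcyclohex-2-en-1-one F2, and TBSOTf/2,6-lutidine its silyl ether (R)-5-(tert-butyldimethylsilyloxy)-2-methylcyclohex-2-en-1-one F3. Conjugate addition of 6 to F3, alkylation of the enolate with 3-chloro-2-(chloromethyl)prop-1-ene and closure with LiN(i-Pr)2 would give 7α-(tert-butyldimethylsilyloxy)-4α,10β-dimethyl-2-methylidene-9-oxo-5α-decalin-4β-carbonitrile F4. OsO4/NaIO4 cleavage would give the 2,9-diketone 7α-(tert-butyldimethylsilyloxy)-4α,10β-dimethyl-2,9-dioxo-5α-decalin-4β-carbonitrile F5. Equilibrating reduction of the unhindered C2 ketone with Al(O-i-Pr)3 in i-PrOH would give the equatorial alcohol 7α-(tert-butyldimethylsilyloxy)-2α-hydroxy-4α,10β-dimethyl-9-oxo-5α-decalin-4β-carbonitrile F6, and silylation would give 14.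

Step 8. The hydride may be delivered to the wrong face of the allylpalladium complex or to the primary terminus C17, or the complex may lose a β-hydrogen to give a diene. The fallback sets out from 14 and comes back at 22. It places C9 next to a C8 ketone so that its configuration is under thermodynamic control. KN(SiMe3)2 and PhNTf2 would give the enol triflate 2α,7α-bis(tert-butyldimethylsilyloxy)-4β-cyano-4α,10β-dimethyl-5α-decal-8-en-9-yl trifluoromethanesulfonate F7. Suzuki coupling with the 9-borabicyclo[3.3.1]nonane adduct of 2-methyl-2-vinyl-1,3-dioxolane (PdCl2(dppf), K3PO4) would give 2α,7α-bis(tert-butyldimethylsilyloxy)-13,13-(ethylenedioxy)-14,15,17-trinorlabd-8-ene-19-nitrile F8. Hydroboration–oxidation (BH3·THF; NaOH, H2O2) from the α-face would give the C8 alcohol 2α,7α-bis(tert-butyldimethylsilyloxy)-13,13-(ethylenedioxy)-8-hydroxy-14,15,17-trinorlabdane-19-nitrile F9. Oxidation (SO3·pyridine, DMSO, i-Pr2NEt) would give the ketone 2α,7α-bis(tert-butyldimethylsilyloxy)-13,13-(ethylenedioxy)-8-oxo-14,15,17-trinorlabdane-19-nitrile F10, in which the side chain settles equatorial at the epimerisable C9. Wittig methylenation (Ph3P=CH2) would give 22.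

Step 4. Acetic acid (or water from the product) may be eliminated across C7–C8 next to the C9 ketone, or ring B may open by retro-aldol cleavage. The fallback sets out from 12 and comes back at 14. It removes the carbonyl before the acetates are cleaved. NaBH4 would reduce the C9 ketone to 4β-cyano-9-hydroxy-4α,10β-dimethyl-5α-decalin-2α,7α-diyl diacetate F11. K2CO3 in MeOH would then give the triol 2α,7α,9-trihydroxy-4α,10β-dimethyl-5α-decalin-4β-carbonitrile F12. TBSCl and imidazole would silylate the two unhindered hydroxyls to give 2α,7α-bis(tert-butyldimethylsilyloxy)-9-hydroxy-4α,10β-dimethyl-5α-decalin-4β-carbonitrile F13, and oxidation (SO3·pyridine, DMSO, i-Pr2NEt) would give 14.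

Further compounds
F1 | step 2 | (1R)-4-methyl-5-oxocyclohex-3-en-1-yl acetate | C1[C@H](OC(C)=O)CC=C(C)C1=O
F2 | step 2 | (R)-5-hydroxy-2-methylcyclohex-2-en-1-one | C1[C@H](O)CC=C(C)C1=O
F3 | step 2 | (R)-5-(tert-butyldimethylsilyloxy)-2-methylcyclohex-2-en-1-one | C1[C@H](O[Si](C)(C)C(C)(C)C)CC=C(C)C1=O
F4 | step 2 | 7α-(tert-butyldimethylsilyloxy)-4α,10β-dimethyl-2-methylidene-9-oxo-5α-decalin-4β-carbonitrile | C1[C@H](O[Si](C)(C)C(C)(C)C)C[C@H]2[C@@](C)(C#N)CC(=C)C[C@]2(C)C1=O
F5 | step 2 | 7α-(tert-butyldimethylsilyloxy)-4α,10β-dimethyl-2,9-dioxo-5α-decalin-4β-carbonitrile | C1[C@H](O[Si](C)(C)C(C)(C)C)C[C@H]2[C@@](C)(C#N)CC(=O)C[C@]2(C)C1=O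
F6 | step 2 | 7α-(tert-butyldimethylsilyloxy)-2α-hydroxy-4α,10β-dimethyl-9-oxo-5α-decalin-4β-carbonitrile | C1[C@H](O[Si](C)(C)C(C)(C)C)C[C@H]2[C@@](C)(C#N)C[C@H](O)C[C@]2(C)C1=O
F7 | step 8 | 2α,7α-bis(tert-butyldimethylsilyloxy)-4β-cyano-4α,10β-dimethyl-5α-decal-8-en-9-yl trifluoromethanesulfonate | C1[C@H](O[Si](C)(C)C(C)(C)C)C[C@H]2[C@@](C)(C#N)C[C@H](O[Si](C)(C)C(C)(C)C)C[C@]2(C)C(OS(=O)(=O)C(F)(F)F)=1
F8 | step 8 | 2α,7α-bis(tert-butyldimethylsilyloxy)-13,13-(ethylenedioxy)-14,15,17-trinorlabd-8-ene-19-nitrile | C1[C@H](O[Si](C)(C)C(C)(C)C)C[C@H]2[C@@](C)(C#N)C[C@H](O[Si](C)(C)C(C)(C)C)C[C@]2(C)C(CCC3(C)OCCO3)=1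
F9 | step 8 | 2α,7α-bis(tert-butyldimethylsilyloxy)-13,13-(ethylenedioxy)-8-hydroxy-14,15,17-trinorlabdane-19-nitrile (9α-H, C8 configuration immaterial) | OC1[C@H](O[Si](C)(C)C(C)(C)C)C[C@H]2[C@@](C)(C#N)C[C@H](O[Si](C)(C)C(C)(C)C)C[C@]2(C)[C@H]1CCC3(C)OCCO3
F10 | step 8 | 2α,7α-bis(tert-butyldimethylsilyloxy)-13,13-(ethylenedioxy)-8-oxo-14,15,17-trinorlabdane-19-nitrile (9α-H) | O=C1[C@H](O[Si](C)(C)C(C)(C)C)C[C@H]2[C@@](C)(C#N)C[C@H](O[Si](C)(C)C(C)(C)C)C[C@]2(C)[C@H]1CCC3(C)OCCO3
F11 | step 4 | 4β-cyano-9-hydroxy-4α,10β-dimethyl-5α-decalin-2α,7α-diyl diacetate (C9 configuration immaterial) | C1[C@H](OC(C)=O)C[C@H]2[C@@](C)(C#N)C[C@H](OC(C)=O)C[C@]2(C)C1O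
F12 | step 4 | 2α,7α,9-trihydroxy-4α,10β-dimethyl-5α-decalin-4β-carbonitrile | C1[C@H](O)C[C@H]2[C@@](C)(C#N)C[C@H](O)C[C@]2(C)C1O
F13 | step 4 | 2α,7α-bis(tert-butyldimethylsilyloxy)-9-hydroxy-4α,10β-dimethyl-5α-decalin-4β-carbonitrile | C1[C@H](O[Si](C)(C)C(C)(C)C)C[C@H]2[C@@](C)(C#N)C[C@H](O[Si](C)(C)C(C)(C)C)C[C@]2(C)C1O
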